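**Last readings.** South-east ends higher than south-west: 64.4% of target against 56.2% at 2.50 d.

all flasks: starting material 0.80 M
- south-west: free catalyst 0.81 mM; run made earlier
- south-east: free catalyst 1.3 mM; run made earlier
- flask: free catalyst 0.58 mM

| south-west: time / d | south-west: target / % | south-east: time / d | south-east: target / % |
|---|---|---|---|
| 0.333 | 24.4 | 0.208 | 24.0 |
| 0.625 | 37.0 | 0.333 | 32.2 |
| 1.04 | 45.7 | 0.417 | 38.6 |
| 1.25 | 49.3 | 0.625 | 46.9 |
| 1.67 | 53.2 | 1.04 | 56.9 |
| 2.08 | 55.4 | 1.67 | 63.0 |
| 2.50 | 56.2 | 2.50 | 64.4 |

(scatter of a reading: 0.5 percentage points)

- the numbers in the tables scatter by 0.5 percentage points (one standard deviation)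

1. apparent order in free catalyst when 20% of the starting material are converted (percent change of the rate of making target for one percent more free catalyst charged)

I follow one molecule of starting material and assume a fork: it goes to target through the catalyst, or into some loss that ignores the catalyst. At equal starting material, the odds of that fork then move with the catalyst as the rate of making target does. As a whole-run stand-in I take F, the target over the rest of the charge.

**Catalyst charge.** By hand, odds proportional to the charge would grow 1.60-fold. But F is 1.28 in south-west and 1.81 in south-east, a 1.41-fold rise. So n = 0.726: this is the fork order, the logarithm of the odds ratio over that of the charge ratio.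

**Waiting longer.** South-west still gains 0.8 percentage points over its last interval, against a scatter of 0.5 points. So n stays a reading, yet I commit to it for the flask.

**The check.** The forecast says 0.9, “with moderate uncertainty”, and the flask gives 0.75.

    2 starting material → homo dimer (k = 8.14 × 10⁻⁴ /M/min)
    catalyst intermediate A → catalyst intermediate B (k = 2.32 /min)
    starting material + free catalyst → catalyst intermediate A (k = 2.60 /M/min)
    2 free catalyst ⇌ resting dimer (K = 2100 /M, k = 49.7 /M/min)
    catalyst intermediate B → free catalyst + target (k = 33.5 /min)

**Resting dimer.** Homo dimer is the loss that ignores the catalyst, and resting dimer, the off-cycle resting state, holds 41.3% of the flask's catalyst at 0.400 d. Part of the shortfall from first order comes from the passing of free catalyst into resting dimer, both ways: the same flask with that step taken away has order 1.0. That is a gain of 0.25, beside the 0.274 that n leaves below first order. The return of resting dimer to free catalyst pulls the other way: with that return taken away, the flask's order falls to 0.41, and its rate at 20% conversion falls to 0.444 times the actual 0.524 M/d.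

The runs are simulated with constants of no real substance; the scatter is artificial.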